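Germacrane numbering is used for every intermediate: ring C1–C10, lactone carbons C11–C13, C14 on C10, C15 on C4.

## The problem

Compound 47 is a ten-membered carbocycle with a trans-fused α-methylene-γ-lactone across C6–C7, two ring-cis trisubstituted olefins (C1=C10 and C4=C5) that each carry an allylic CH2OH group, and two different esters on the cis C8/C9 diol. The four contiguous ring stereocentres (6R,7S,8R,9S) must be set on a medium ring of uncertain conformation; the fifth centre comes with (S)-2-methylbutanoic acid 43. C8 and C9 are best made together; C8 can then steer C7 (1,2-induction at the α-carbon of a C6 ketone) and, through chelation, C6 (1,3-induction), so one early centre in a six-membered ring can be relayed to all four. The α-methylene lactone is a Michael acceptor and will not survive amines, thiolates or strong base for long. The C8 and C9 esters are cis on neighbouring carbons and can exchange places under base, and the C9 acetate is 1,3 to the free C14 hydroxyl. Esters therefore go on late, each onto a lone hydroxyl, and the last deprotection must be acidic or neutral. The feature that opens the key step is the array O–C6, C7, C8(O), C9(O), C10=C1: it is what a [3,3] shift of a 3-oxido-1,5-diene leaves behind, so C1 and C6 can start as neighbours in a cyclohexene that already holds the cis C4=C5 bond.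

## Retrosynthesis

**Esters and protecting groups (47 back to 41).** The two acyl C–O bonds and the two silyl ethers are cut. Each acylation is done while the neighbouring oxygen is still an ether: the C8 methoxymethyl ether of 41 is removed first (42) and esterified with 43 (44), then the C9 4-methoxybenzyl ether is cleaved (45) and acetylated (46). The opposite order would place a free C8 hydroxyl beside a C9 acetate under basic acylation. Triisopropylsilyl ethers on O14 and O15 go last under buffered HF.

**Lactone (41 back to 33).** The exocyclic C11=C13 bond is cut to the saturated lactone 38, the lactone C–O bond and the C6 carbinol to keto ester 36, and the C7–C11 bond to ketone 33 and methyl bromoacetate 34. Carrying C11 on the carbinol vinyl group was weighed against this and rejected, because it needs a far less accessible trisubstituted vinyl metal. The forward steps must alkylate C7 trans to O8 and reduce C6 under chelation by the C8 ether.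

**Ring expansion (33 back to 30).** The C8–C9 bond is cut and C1 is rejoined to C6. This turns the ten-membered dienone into the cis-1,2-dialkenylcyclohex-2-enol 30, with a single pair of stereocentres and both olefin geometries stored as enol ether geometries. Against a direct macrocyclisation it offers ring, C8–C9 bond and two stereocentres in one step without dilution. It demands a chair transition state and an enolate that survives until it is quenched.

**Carbinol (30 back to 26 and 20).** The C6–C7 bond is cut to enone 26 and the vinyl ether 20, whose cis-β-lithio derivative delivers the Z enol ether directly. The new vinyl group must enter cis to the C1 side chain, against the usual preference of 6-alkenylcyclohexenones. The C14 oxygen is therefore left free in 26 to bind the metal and direct the addition, and is silylated afterwards (29 to 30).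

**Enol ether and enone (26 back to 21 and 17).** The C9=C10 bond is cut by a Wittig disconnection to ketone 21 and phosphonium salt 17. The olefination must come before C6 is oxidised (24 to 25), because a C6 ketone beside the C10 ketone would make C1 the centre of a 1,3-diketone and destroy it.

**Cyclohexene (21 back to 6 and 11).** The C1–C6 and C2–C3 bonds are cut by a Diels–Alder disconnection to diene 6 and enone 11. This is the only place where absolute configuration is introduced (C1). The three silyl groups are graded (trimethylsilyl on O6, triethylsilyl on O14, triisopropylsilyl on O15) so that they can be removed one at a time.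

**Building blocks.** Diene 6 comes from prenyl acetate 1 by way of 2–5; enone 11 from methyl glycolate 7 and vinylmagnesium bromide 9 by way of 8; salt 17 from 4-methoxybenzyl alcohol 12, chloromethyl methyl sulfide 13 and triphenylphosphine 15 by way of 14; vinyl ether 20 from 2-chloroethanol 18 by way of 19.

## Roads not taken

Alternative 1: The lactone is made last. With ring, esters and silyl ethers in place, a C6 hydroxyl and a C7 ethynyl group are joined by one carbon from CO (PdCl2, SnCl2, PPh3), forming the C11–C12 and C12–O bonds and giving A1, one desilylation from the target.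
- Merits: the Michael acceptor appears only at the end under neutral conditions; no enolate is ever generated next to the C8 oxygen; the C6/C7 relationship is fixed before the ring is stressed.
- Weak points: it says nothing about how the ten-membered ring and the four contiguous centres arise. The substrate holds an allylic acetate at C9 that zerovalent palladium formed under CO could ionise, and SnCl2 is a Lewis acid toward the allylic esters.
- Comparison: this endgame is shorter and gentler than the eight steps that follow the ring expansion here, and in that respect it is better. The chosen plan sets against it that one step delivers the ring together with C8 and C9.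

Alternative 2: The ring is closed at the bis-allylic C2–C3 bond. KN(SiMe3)2 deprotonates a C2 allylic sulfone and the carbanion displaces a C3 allylic bromide in the same chain, giving sulfone A2.
- Merits: a well-tried way to ten-membered dienes. Every stereocentre and both olefin geometries are set in open chain by reliable methods, and the outcome does not depend on a chair/boat choice or on the life of a β-alkoxy enolate.
- Weak points: a long linear route to a chain with four contiguous centres and two Z trisubstituted olefins; six protecting groups of five kinds; high dilution; SN2′ competition at the allylic bromide; and a reductive desulfonylation next to allylic C–O bonds that can be lost or transposed.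
- Comparison: in stereochemical certainty it is probably the stronger road. The chosen plan answers with step economy: the cyclohexene comes from a catalytic Diels–Alder reaction and C8, C9 and the ring are formed together.

Alternative 3: The ring is closed at C9–C10 on the preformed lactone. CrCl2 with catalytic NiCl2 turns a C10 alkenyl iodide into an alkenylchromium species that adds to a C9 aldehyde, giving the C9 alcohol A3.
- Merits: very chemoselective; the lactone and the C8 ester are tolerated, and only acetylation and desilylation remain.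
- Weak points: the C9 configuration is left to macrocyclic control. The aldehyde bears an α-acyloxy group and is prone to epimerisation and elimination, the Z alkenyl iodide with its CH2O substituent must be made separately, and the α-methylene lactone is exposed to divalent chromium for a long, dilute reaction.
- Comparison: its endgame is shorter than the present one. The chosen plan sets C9 together with C8 by a concerted step whose stereochemical course follows from alkene geometry rather than ring conformation.

Key step: step 18

Assumption: the (S)-configured catalyst in step 12 is taken to give the sense of induction needed for 21; if the adduct proves antipodal, the (R)-configured catalyst is used and nothing else changes.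

## Route

Step 1
Reactants: 1 3-methylbut-2-en-1-yl acetate
Product: 2 (E)-4-hydroxy-3-methylbut-2-en-1-yl acetate
Conditions: SeO2 (cat.), t-BuOOH, salicylic acid (cat.), CH2Cl2, rt
Reagents that add atoms: tert-butyl hydroperoxide CC(C)(C)OO
Why: SeO2-catalysed allylic oxidation (ene reaction, then [2,3] shift) occurs at the methyl group trans to the CH2OAc chain, so only the E allylic alcohol should form.

Step 2
Reactants: 2 (E)-4-hydroxy-3-methylbut-2-en-1-yl acetate
Product: 3 (E)-3-methyl-4-(triisopropylsilyloxy)but-2-en-1-yl acetate
Conditions: i-Pr3SiCl, imidazole, DMF, rt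
Reagents that add atoms: triisopropylsilyl chloride CC(C)[Si](Cl)(C(C)C)C(C)C
Why: Silylation of a primary alcohol; the triisopropylsilyl ether on the future O15 is chosen because it must survive fluoride, base and KH later.

Step 3
Reactants: 3 (E)-3-methyl-4-(triisopropylsilyloxy)but-2-en-1-yl acetate
Product: 4 (E)-3-methyl-4-(triisopropylsilyloxy)but-2-en-1-ol
Conditions: K2CO3 (cat.), MeOH, 0 °C
Reagents that add atoms: none
Why: Base-catalysed transesterification removes the acetate; the hindered silyl ether is inert to methanolic carbonate.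

Step 4
Reactants: 4 (E)-3-methyl-4-(triisopropylsilyloxy)but-2-en-1-ol
Product: 5 (E)-3-methyl-4-(triisopropylsilyloxy)but-2-enal
Conditions: MnO2, CH2Cl2, rt
Reagents that add atoms: none
Why: MnO2 oxidation of a primary allylic alcohol under neutral conditions, which should leave the olefin geometry untouched.

Step 5
Reactants: 5 (E)-3-methyl-4-(triisopropylsilyloxy)but-2-enal
Product: 6 (E)-1-(trimethylsilyloxy)-3-[(triisopropylsilyloxy)methyl]buta-1,3-diene
Conditions: Me3SiOTf, Et3N, Et2O, 0 °C
Reagents that add atoms: trimethylsilyl trifluoromethanesulfonate C[Si](C)(C)OS(=O)(=O)C(F)(F)F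
Why: Vinylogous silyl enol ether formation (O-silylation, then γ-deprotonation); the s-trans enal gives the 1E dienol ether, and the proton should be lost from the methyl group because the other γ-position is shielded by its bulky silyl ether.

Step 6
Reactants: 7 methyl glycolate
Product: 8 methyl 2-(triethylsilyloxy)acetate
Conditions: Et3SiCl, imidazole, CH2Cl2, 0 °C
Reagents that add atoms: triethylsilyl chloride CC[Si](Cl)(CC)CC
Why: Silylation; the triethylsilyl group on the future O14 is the one silyl ether that must come off selectively at the enone stage (step 15).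

Step 7
Reactants: 8 methyl 2-(triethylsilyloxy)acetate; 9 vinylmagnesium bromide
Product: 11 1-(triethylsilyloxy)but-3-en-2-one, via N-methoxy-N-methylamide 10 (not isolated)
Conditions: MeNH(OMe)·HCl, i-PrMgCl, THF, −20 °C; then 9, −20 → 0 °C; inverse quench into cold aq. citric acid
Reagents that add atoms: none
Why: Aminolysis of the ester by the magnesium amide, then addition of the vinyl organomagnesium reagent to the N-methoxy-N-methylamide, whose chelated tetrahedral intermediate prevents a second addition; the acidic inverse quench keeps the liberated amine from adding to the enone.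

Step 8
Reactants: 12 4-methoxybenzyl alcohol; 13 chloromethyl methyl sulfide
Product: 14 1-methoxy-4-[(methylsulfanylmethoxy)methyl]benzene
Conditions: NaH, NaI (cat.), DME, 0 °C → rt
Reagents that add atoms: none
Why: Williamson ether synthesis with an α-chloro sulfide, a standard way to O,S-acetals.

Step 9
Reactants: 14 1-methoxy-4-[(methylsulfanylmethoxy)methyl]benzene; 15 triphenylphosphine
Product: 17 [(4-methoxybenzyloxy)methyl]triphenylphosphonium chloride, via chloromethyl ether 16 (not isolated)
Conditions: SO2Cl2, CH2Cl2, −78 °C; concentrate; then 15, toluene, rt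
Reagents that add atoms: sulfuryl chloride O=S(=O)(Cl)Cl
Why: S-chlorination and fragmentation of the O,S-acetal gives the chloromethyl ether, which quaternises PPh3 by SN2 displacement; the sulfur is far more nucleophilic than the anisole ring at −78 °C.

Step 10
Reactants: 18 2-chloroethanol
Product: 19 1-chloro-2-(methoxymethoxy)ethane
Conditions: MeOCH2Cl, i-Pr2NEt, CH2Cl2, 0 °C → rt
Reagents that add atoms: chloromethyl methyl ether COCCl
Why: O-alkylation of the alcohol by the chloromethyl ether (acetal formation).

Step 11
Reactants: 19 1-chloro-2-(methoxymethoxy)ethane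
Product: 20 (methoxymethoxy)ethene
Conditions: KOt-Bu, DMSO, 20 → 60 °C, product distilled out
Reagents that add atoms: none
Why: E2 dehydrochlorination of a 2-chloroethyl ether, the usual route to simple vinyl ethers.

Step 12
Reactants: 6 (E)-1-(trimethylsilyloxy)-3-[(triisopropylsilyloxy)methyl]buta-1,3-diene; 11 1-(triethylsilyloxy)but-3-en-2-one
Product: 21 1-[(1R,2S)-4-[(triisopropylsilyloxy)methyl]-2-(trimethylsilyloxy)cyclohex-3-en-1-yl]-2-(triethylsilyloxy)ethan-1-one
Conditions: (S)-B-(o-tolyl)oxazaborolidine from α,α-diphenylprolinol, activated with (CF3SO2)2NH (15 mol %), CH2Cl2, −78 °C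
Reagents that add atoms: none
Why: Catalytic asymmetric Diels–Alder reaction; the 1-silyloxy group and the 3-substituent both send the unsubstituted diene terminus to the enone β-carbon, so the acyl-bearing carbon (C1) ends next to the oxygenated carbon (C6). The chiral boron cation bound to the ketone shields one enone face and sets C1; the endo mode gives the cis C6 silyl ether, a centre erased in step 14.

Step 13
Reactants: 21 Diels–Alder adduct; 17 [(4-methoxybenzyloxy)methyl]triphenylphosphonium chloride
Product: 24 (1S,6S)-6-[(Z)-1-(4-methoxybenzyloxy)-3-(triethylsilyloxy)prop-1-en-2-yl]-3-[(triisopropylsilyloxy)methyl]cyclohex-2-en-1-ol, via phosphorus ylide 22 (not isolated), via trimethylsilyl ether 23 (not isolated)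
Conditions: 17, KN(SiMe3)2, THF, −78 °C; then 21, −78 → 0 °C; then K2CO3, MeOH, 0 °C
Reagents that add atoms: none
Why: Wittig olefination of the α-silyloxy ketone with a non-stabilised alkoxymethylidene ylide; the alkoxy group is expected cis to the CH2OSi group and trans to the bulky ring carbon C1, the geometry the key step needs. Brief methanolysis with K2CO3 then removes only the trimethylsilyl ether.

Step 14
Reactants: 24 allylic alcohol
Product: 25 (6S)-6-[(Z)-1-(4-methoxybenzyloxy)-3-(triethylsilyloxy)prop-1-en-2-yl]-3-[(triisopropylsilyloxy)methyl]cyclohex-2-en-1-one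
Conditions: MnO2, CH2Cl2, rt
Reagents that add atoms: none
Why: MnO2 oxidation of the secondary allylic alcohol; the neutral heterogeneous oxidant should leave the enol ether and the epimerisable C1 (α to the new ketone and allylic) intact.

Step 15
Reactants: 25 enone
Product: 26 (6S)-6-[(Z)-3-hydroxy-1-(4-methoxybenzyloxy)prop-1-en-2-yl]-3-[(triisopropylsilyloxy)methyl]cyclohex-2-en-1-one
Conditions: Bu4NF, AcOH (1:1), THF, 0 °C
Reagents that add atoms: none
Why: Fluoride desilylation; the primary triethylsilyl ether is cleaved much faster than the primary triisopropylsilyl ether, and the acetic acid buffer keeps the medium from enolising C1.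

Step 16
Reactants: 26 hydroxy enone; 20 (methoxymethoxy)ethene
Product: 29 (1R,6S)-6-[(Z)-3-hydroxy-1-(4-methoxybenzyloxy)prop-1-en-2-yl]-1-[(Z)-2-(methoxymethoxy)ethenyl]-3-[(triisopropylsilyloxy)methyl]cyclohex-2-en-1-ol, via vinyllithium reagent 27 (not isolated), via vinylcerium reagent 28 (not isolated)
Conditions: 20 (4 equiv), s-BuLi, THF, −78 °C; CeCl3, −78 °C; then 26, −78 °C; aq. NH4Cl
Reagents that add atoms: none
Why: Alkoxide-directed 1,2-addition of an organocerium reagent; the first equivalent turns the C14 hydroxyl into a cerium alkoxide that binds the C6 carbonyl oxygen, which holds the C1 side chain pseudo-equatorial and brings the vinyl group to the carbonyl face syn to that chain. The new vinyl group should therefore be cis to the C1 alkenyl group and the hydroxyl trans. The Z geometry comes from acetal-directed cis-β-lithiation of 20 and is retained; cerium suppresses enolisation at C1 and conjugate addition.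

Step 17
Reactants: 29 diol
Product: 30 (1R,6S)-1-[(Z)-2-(methoxymethoxy)ethenyl]-6-[(Z)-1-(4-methoxybenzyloxy)-3-(triisopropylsilyloxy)prop-1-en-2-yl]-3-[(triisopropylsilyloxy)methyl]cyclohex-2-en-1-ol
Conditions: i-Pr3SiCl, imidazole, DMF, 0 °C
Reagents that add atoms: triisopropylsilyl chloride CC(C)[Si](Cl)(C(C)C)C(C)C
Why: Silylation of the primary alcohol only; the tertiary carbinol is too hindered to react, and the triisopropylsilyl group is chosen because it resists migration to an alkoxide in the next step.

Step 18
Reactants: 30 cis-1,2-dialkenylcyclohex-2-enol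
Product: 33 (2E,6Z,8S,9R)-9-(methoxymethoxy)-8-(4-methoxybenzyloxy)-3,7-bis[(triisopropylsilyloxy)methyl]cyclodeca-2,6-dien-1-one, via potassium alkoxide 31 (not isolated), via potassium enolate 32 (not isolated)
Conditions: KH, 18-crown-6, THF, −20 → 10 °C; then cannulated into AcOH, THF, −78 °C
Reagents that add atoms: none
Why: Deprotonation gives alkoxide 31, whose C1–C6 bond is weakened by the oxyanion and by the two alkenyl groups on C6; a concerted [3,3] shift through a chair, in which C8 bonds to C9 as C1–C6 breaks, gives the ten-membered dienolate 32, protonated at C7 on inverse acidic quench (anionic oxy-Cope rearrangement, the known ring expansion of 1,2-dialkenylcyclohexanols to cyclodec-5-enones, here with enol ether termini). The ten-membered ring is formed not by end-to-end cyclisation but by four-atom ring expansion of the cyclohexene through a six-membered transition state spanning C8–C7–C6/C1–C10–C9, so no dilution is needed. Because the two alkenyl groups are cis, the chair has C2 axial on C1 and the oxygen axial on C6; C2 therefore ends cis to C9 across the new C1=C10 bond, and the cyclohexene olefin becomes the ring-cis C4=C5 bond. C8 is set by the Z enol ether, which places O8 axial, and C9 by the enol ether in which O9 is trans to C1, which places O9 equatorial; an axial/equatorial pair gives the erythro (ring-cis) 8,9-diether, and the (1R,6S) configuration of 30 fixes the sense as 8R,9S. The step needs the chair to beat the boat, which would invert the C8/C9 relationship, and to beat the other chair with C5 axial, which would give the ring-trans C1=C10 olefin; the cis arrangement of the arms and the C14 substituent on C10, which clashes with C7–H in a boat, should favour the wanted path. It also needs enolate 32 to outlive β-elimination of the C8 alkoxy group, so the temperature is held at the lowest that sustains rearrangement and the mixture is transferred into cold acetic acid as soon as 30 is consumed. Silyl migration to the alkoxide is suppressed by the triisopropylsilyl groups.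

Step 19
Reactants: 33 cyclodecadienone; 34 methyl bromoacetate
Product: 36 methyl 2-[(1R,3E,7Z,9S,10R)-10-(methoxymethoxy)-9-(4-methoxybenzyloxy)-2-oxo-4,8-bis[(triisopropylsilyloxy)methyl]cyclodeca-3,7-dien-1-yl]acetate, via lithium enolate 35 (not isolated)
Conditions: LiN(SiMe3)2, THF, −78 °C; then 34, DMPU, −78 → −40 °C
Reagents that add atoms: none
Why: Kinetic deprotonation of the enone at the α′-carbon C7 and SN2 alkylation of the cross-conjugated lithium enolate; in the relaxed ring-cis enolate the electrophile should enter from the ring periphery anti to the adjacent C8 alkoxy group, as with 3-alkoxycycloalkanone enolates, giving the trans C7/C8 arrangement. Working at −78 to −40 °C limits β-elimination of the C8 ether.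

Step 20
Reactants: 36 keto ester
Product: 38 (6R,7S,8R,9S)-8-O-methoxymethyl-9-O-(4-methoxybenzyl)-14,15-bis-O-(triisopropylsilyl)-8,9,14,15-tetrahydroxy-13-norgermacra-1(10)Z,4E-dien-12,6-olide, via hydroxy ester 37 (not isolated)
Conditions: Zn(BH4)2, Et2O, −30 °C; then pyridinium p-toluenesulfonate (cat.), CH2Cl2, rt
Reagents that add atoms: none
Why: Chelation-controlled 1,2-reduction; zinc bridges the C6 carbonyl and the C8 methoxymethyl ether oxygens and hydride adds anti to the C7 side chain, which should place O6 cis to O8 and trans to the side chain (both controls reinforce for this C7/C8 pattern). The γ-hydroxy ester then closes to the trans-fused lactone under mild acid (lactonisation).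

Step 21
Reactants: 38 saturated lactone
Product: 41 8-O-methoxymethyl-9-O-(4-methoxybenzyl)-14,15-bis-O-(triisopropylsilyl) ether of (6R,7S,8R,9S)-8,9,14,15-tetrahydroxygermacra-1(10)Z,4E,11(13)-trien-12,6-olide, via Mannich base 39 (not isolated), via ammonium iodide 40 (not isolated)
Conditions: LiN(i-Pr)2, THF, −78 °C; CH2=NMe2 I, −78 → 0 °C; then MeI, MeOH, rt; then aq. NaHCO3, CH2Cl2
Reagents that add atoms: dimethyl(methylidene)ammonium iodide C=[N+](C)C.[I-]
Why: Mannich reaction of the lactone enolate with the iminium salt, then quaternisation and base-induced elimination of trimethylamine (α-methylenation); the enolate has no leaving group at its β-position and C7 is not acidic, so the ring centres are not at risk.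

Step 22
Reactants: 41 α-methylene lactone
Product: 42 9-O-(4-methoxybenzyl)-14,15-bis-O-(triisopropylsilyl) ether of the same tetrahydroxy lactone (free C8 hydroxyl)
Conditions: Me3SiOTf, 2,2′-bipyridyl, CH2Cl2, 0 °C; then H2O
Reagents that add atoms: none
Why: Acetal cleavage by silyl triflate activation in the presence of 2,2′-bipyridyl gives a pyridinium intermediate that water hydrolyses; these near-neutral conditions should remove the methoxymethyl group without touching the 4-methoxybenzyl ether, the silyl ethers or the lactone.

Step 23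
Reactants: 42 C8 alcohol; 43 (S)-2-methylbutanoic acid
Product: 44 8-O-[(S)-2-methylbutanoyl]-9-O-(4-methoxybenzyl)-14,15-bis-O-(triisopropylsilyl) derivative of the tetrahydroxy lactone
Conditions: i-PrN=C=N-i-Pr, DMAP (4-dimethylaminopyridine, cat.), CH2Cl2, 0 °C → rt
Reagents that add atoms: none
Why: Steglich esterification of the lone C8 hydroxyl while O9 is still an ether, so no acyl migration is possible; activation as the O-acylisourea at 0 °C should not epimerise the α-branched acid.

Step 24
Reactants: 44 C8 ester
Product: 45 8-O-[(S)-2-methylbutanoyl]-14,15-bis-O-(triisopropylsilyl) derivative of the tetrahydroxy lactone (free C9 hydroxyl)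
Conditions: DDQ, CH2Cl2, pH 7 phosphate buffer, 0 °C
Reagents that add atoms: none
Why: Oxidative cleavage of the 4-methoxybenzyl ether by benzylic hydride abstraction under buffered conditions; the product is acetylated at once to forestall migration of the C8 acyl group to O9.

Step 25
Reactants: 45 C9 alcohol
Product: 46 9-O-acetyl-8-O-[(S)-2-methylbutanoyl]-14,15-bis-O-(triisopropylsilyl) derivative of the tetrahydroxy lactone
Conditions: Ac2O, pyridine, DMAP (cat.), CH2Cl2, 0 °C
Reagents that add atoms: acetic anhydride CC(=O)OC(C)=O
Why: Acyl transfer with nucleophilic catalysis; acetylation of the allylic C9 hydroxyl at 0 °C should be faster than migration of the branched acyl group.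

Step 26
Reactants: 46 bis-silyl ether
Product: 47 9-O-acetyl-8-O-[(S)-2-methylbutanoyl]-(6R,7S,8R,9S)-8,9,14,15-tetrahydroxygermacra-1(10)Z,4E,11(13)-trien-12,6-olide (CNP0207247.12)
Conditions: HF·pyridine, pyridine, THF, 0 °C → rt
Reagents that add atoms: none
Why: Fluoride cleavage of both primary silyl ethers under buffered acidic conditions, which should spare the esters and the α-methylene lactone and not promote acyl migration to the freed C14 hydroxyl.

## Compound list

1 | 3-methylbut-2-en-1-yl acetate | CC(C)=CCOC(C)=O | starting material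
2 | (E)-4-hydroxy-3-methylbut-2-en-1-yl acetate | CC(=O)OC/C=C(\C)CO | intermediate
3 | (E)-3-methyl-4-(triisopropylsilyloxy)but-2-en-1-yl acetate | CC(=O)OC/C=C(\C)CO[Si](C(C)C)(C(C)C)C(C)C | intermediate
4 | (E)-3-methyl-4-(triisopropylsilyloxy)but-2-en-1-ol | OC/C=C(\C)CO[Si](C(C)C)(C(C)C)C(C)C | intermediate
5 | (E)-3-methyl-4-(triisopropylsilyloxy)but-2-enal | O=C/C=C(\C)CO[Si](C(C)C)(C(C)C)C(C)C | intermediate
6 | (E)-1-(trimethylsilyloxy)-3-[(triisopropylsilyloxy)methyl]buta-1,3-diene | C=C(CO[Si](C(C)C)(C(C)C)C(C)C)/C=C/O[Si](C)(C)C | intermediate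
7 | methyl glycolate | COC(=O)CO | starting material
8 | methyl 2-(triethylsilyloxy)acetate | COC(=O)CO[Si](CC)(CC)CC | intermediate
9 | vinylmagnesium bromide | C=C[Mg]Br | starting material
10 | N-methoxy-N-methyl-2-(triethylsilyloxy)acetamide (not isolated) | CON(C)C(=O)CO[Si](CC)(CC)CC | intermediate
11 | 1-(triethylsilyloxy)but-3-en-2-one | C=CC(=O)CO[Si](CC)(CC)CC | intermediate
12 | 4-methoxybenzyl alcohol | COc1ccc(CO)cc1 | starting material
13 | chloromethyl methyl sulfide | CSCCl | starting material
14 | 1-methoxy-4-[(methylsulfanylmethoxy)methyl]benzene | COc1ccc(COCSC)cc1 | intermediate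
15 | triphenylphosphine | c1ccc(cc1)P(c1ccccc1)c1ccccc1 | starting material
16 | 1-[(chloromethoxy)methyl]-4-methoxybenzene (not isolated) | COc1ccc(COCCl)cc1 | intermediate
17 | [(4-methoxybenzyloxy)methyl]triphenylphosphonium chloride | COc1ccc(COC[P+](c2ccccc2)(c2ccccc2)c2ccccc2)cc1.[Cl-] | intermediate
18 | 2-chloroethanol | OCCCl | starting material
19 | 1-chloro-2-(methoxymethoxy)ethane | COCOCCCl | intermediate
20 | (methoxymethoxy)ethene | COCOC=C | intermediate
21 | 1-[(1R,2S)-4-[(triisopropylsilyloxy)methyl]-2-(trimethylsilyloxy)cyclohex-3-en-1-yl]-2-(triethylsilyloxy)ethan-1-one (cis; ring C1 = germacrane C1, ring C2 = C6) | C[Si](C)(C)O[C@H]1C=C(CO[Si](C(C)C)(C(C)C)C(C)C)CC[C@H]1C(=O)CO[Si](CC)(CC)CC | intermediate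
22 | [(4-methoxybenzyloxy)methylidene]triphenylphosphorane (not isolated) | COc1ccc(COC=P(c2ccccc2)(c2ccccc2)c2ccccc2)cc1 | intermediate
23 | trimethylsilyl ether of 24 (not isolated) | C[Si](C)(C)O[C@H]1C=C(CO[Si](C(C)C)(C(C)C)C(C)C)CC[C@H]1/C(CO[Si](CC)(CC)CC)=C/OCc1ccc(OC)cc1 | intermediate
24 | (1S,6S)-6-[(Z)-1-(4-methoxybenzyloxy)-3-(triethylsilyloxy)prop-1-en-2-yl]-3-[(triisopropylsilyloxy)methyl]cyclohex-2-en-1-ol | O[C@H]1C=C(CO[Si](C(C)C)(C(C)C)C(C)C)CC[C@H]1/C(CO[Si](CC)(CC)CC)=C/OCc1ccc(OC)cc1 | intermediate
25 | (6S)-6-[(Z)-1-(4-methoxybenzyloxy)-3-(triethylsilyloxy)prop-1-en-2-yl]-3-[(triisopropylsilyloxy)methyl]cyclohex-2-en-1-one | O=C1C=C(CO[Si](C(C)C)(C(C)C)C(C)C)CC[C@H]1/C(CO[Si](CC)(CC)CC)=C/OCc1ccc(OC)cc1 | intermediate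
26 | (6S)-6-[(Z)-3-hydroxy-1-(4-methoxybenzyloxy)prop-1-en-2-yl]-3-[(triisopropylsilyloxy)methyl]cyclohex-2-en-1-one | O=C1C=C(CO[Si](C(C)C)(C(C)C)C(C)C)CC[C@H]1/C(CO)=C/OCc1ccc(OC)cc1 | intermediate
27 | (Z)-2-(methoxymethoxy)ethenyllithium (not isolated) | [Li]/C=C\OCOC | intermediate
28 | (Z)-2-(methoxymethoxy)ethenylcerium dichloride (not isolated) | Cl[Ce](Cl)/C=C\OCOC | intermediate
29 | (1R,6S)-6-[(Z)-3-hydroxy-1-(4-methoxybenzyloxy)prop-1-en-2-yl]-1-[(Z)-2-(methoxymethoxy)ethenyl]-3-[(triisopropylsilyloxy)methyl]cyclohex-2-en-1-ol | O[C@]1(/C=C\OCOC)C=C(CO[Si](C(C)C)(C(C)C)C(C)C)CC[C@H]1/C(CO)=C/OCc1ccc(OC)cc1 | intermediate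
30 | (1R,6S)-1-[(Z)-2-(methoxymethoxy)ethenyl]-6-[(Z)-1-(4-methoxybenzyloxy)-3-(triisopropylsilyloxy)prop-1-en-2-yl]-3-[(triisopropylsilyloxy)methyl]cyclohex-2-en-1-ol | O[C@]1(/C=C\OCOC)C=C(CO[Si](C(C)C)(C(C)C)C(C)C)CC[C@H]1/C(CO[Si](C(C)C)(C(C)C)C(C)C)=C/OCc1ccc(OC)cc1 | intermediate
31 | potassium alkoxide of 30 (not isolated) | [K+].[O-][C@]1(/C=C\OCOC)C=C(CO[Si](C(C)C)(C(C)C)C(C)C)CC[C@H]1/C(CO[Si](C(C)C)(C(C)C)C(C)C)=C/OCc1ccc(OC)cc1 | intermediate
32 | potassium C6=C7 enolate of 33 as first formed, with O6 cis to C8 (not isolated) | [K+].[O-]/C1=C\[C@@H](OCOC)[C@@H](OCc2ccc(OC)cc2)/C(CO[Si](C(C)C)(C(C)C)C(C)C)=C\CC/C(CO[Si](C(C)C)(C(C)C)C(C)C)=C\1 | intermediate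
33 | (2E,6Z,8S,9R)-9-(methoxymethoxy)-8-(4-methoxybenzyloxy)-3,7-bis[(triisopropylsilyloxy)methyl]cyclodeca-2,6-dien-1-one (ring C1 = germacrane C6, C8 = C9, C9 = C8) | O=C1/C=C(/CO[Si](C(C)C)(C(C)C)C(C)C)CC/C=C(/CO[Si](C(C)C)(C(C)C)C(C)C)[C@H](OCc2ccc(OC)cc2)[C@H](OCOC)C1 | intermediate
34 | methyl bromoacetate | COC(=O)CBr | starting material
35 | lithium C6=C7 enolate of 33, ring-cis (not isolated) | [Li+].[O-]/C1=C/[C@@H](OCOC)[C@@H](OCc2ccc(OC)cc2)/C(CO[Si](C(C)C)(C(C)C)C(C)C)=C\CC/C(CO[Si](C(C)C)(C(C)C)C(C)C)=C\1 | intermediate
36 | methyl 2-[(1R,3E,7Z,9S,10R)-10-(methoxymethoxy)-9-(4-methoxybenzyloxy)-2-oxo-4,8-bis[(triisopropylsilyloxy)methyl]cyclodeca-3,7-dien-1-yl]acetate | O=C1/C=C(/CO[Si](C(C)C)(C(C)C)C(C)C)CC/C=C(/CO[Si](C(C)C)(C(C)C)C(C)C)[C@H](OCc2ccc(OC)cc2)[C@H](OCOC)[C@H]1CC(=O)OC | intermediate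
37 | methyl 2-[(1S,2R,3E,7Z,9S,10R)-2-hydroxy-10-(methoxymethoxy)-9-(4-methoxybenzyloxy)-4,8-bis[(triisopropylsilyloxy)methyl]cyclodeca-3,7-dien-1-yl]acetate (not isolated) | O[C@@H]1/C=C(/CO[Si](C(C)C)(C(C)C)C(C)C)CC/C=C(/CO[Si](C(C)C)(C(C)C)C(C)C)[C@H](OCc2ccc(OC)cc2)[C@H](OCOC)[C@H]1CC(=O)OC | intermediate
38 | (6R,7S,8R,9S)-8-O-methoxymethyl-9-O-(4-methoxybenzyl)-14,15-bis-O-(triisopropylsilyl)-8,9,14,15-tetrahydroxy-13-norgermacra-1(10)Z,4E-dien-12,6-olide (trans-fused, C11 is CH2) | O=C1O[C@@H]2/C=C(/CO[Si](C(C)C)(C(C)C)C(C)C)CC/C=C(/CO[Si](C(C)C)(C(C)C)C(C)C)[C@H](OCc3ccc(OC)cc3)[C@H](OCOC)[C@H]2C1 | intermediate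
39 | 11-(dimethylaminomethyl) derivative of 38, mixture at C11 (not isolated) | CN(C)CC1C(=O)O[C@@H]2/C=C(/CO[Si](C(C)C)(C(C)C)C(C)C)CC/C=C(/CO[Si](C(C)C)(C(C)C)C(C)C)[C@H](OCc3ccc(OC)cc3)[C@H](OCOC)[C@@H]12 | intermediate
40 | trimethylammonium iodide from 39 (not isolated) | C[N+](C)(C)CC1C(=O)O[C@@H]2/C=C(/CO[Si](C(C)C)(C(C)C)C(C)C)CC/C=C(/CO[Si](C(C)C)(C(C)C)C(C)C)[C@H](OCc3ccc(OC)cc3)[C@H](OCOC)[C@@H]12.[I-] | intermediate
41 | 8-O-methoxymethyl-9-O-(4-methoxybenzyl)-14,15-bis-O-(triisopropylsilyl) ether of (6R,7S,8R,9S)-8,9,14,15-tetrahydroxygermacra-1(10)Z,4E,11(13)-trien-12,6-olide | C=C1C(=O)O[C@@H]2/C=C(/CO[Si](C(C)C)(C(C)C)C(C)C)CC/C=C(/CO[Si](C(C)C)(C(C)C)C(C)C)[C@H](OCc3ccc(OC)cc3)[C@H](OCOC)[C@@H]12 | intermediate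
42 | 9-O-(4-methoxybenzyl)-14,15-bis-O-(triisopropylsilyl) ether of the same lactone, free C8 hydroxyl | C=C1C(=O)O[C@@H]2/C=C(/CO[Si](C(C)C)(C(C)C)C(C)C)CC/C=C(/CO[Si](C(C)C)(C(C)C)C(C)C)[C@H](OCc3ccc(OC)cc3)[C@H](O)[C@@H]12 | intermediate
43 | (S)-2-methylbutanoic acid | CC[C@H](C)C(O)=O | starting material
44 | 8-O-[(S)-2-methylbutanoyl]-9-O-(4-methoxybenzyl)-14,15-bis-O-(triisopropylsilyl) derivative of the same lactone | C=C1C(=O)O[C@@H]2/C=C(/CO[Si](C(C)C)(C(C)C)C(C)C)CC/C=C(/CO[Si](C(C)C)(C(C)C)C(C)C)[C@H](OCc3ccc(OC)cc3)[C@H](OC(=O)[C@@H](C)CC)[C@@H]12 | intermediate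
45 | 8-O-[(S)-2-methylbutanoyl]-14,15-bis-O-(triisopropylsilyl) derivative, free C9 hydroxyl | C=C1C(=O)O[C@@H]2/C=C(/CO[Si](C(C)C)(C(C)C)C(C)C)CC/C=C(/CO[Si](C(C)C)(C(C)C)C(C)C)[C@H](O)[C@H](OC(=O)[C@@H](C)CC)[C@@H]12 | intermediate
46 | 9-O-acetyl-8-O-[(S)-2-methylbutanoyl]-14,15-bis-O-(triisopropylsilyl) derivative | C=C1C(=O)O[C@@H]2/C=C(/CO[Si](C(C)C)(C(C)C)C(C)C)CC/C=C(/CO[Si](C(C)C)(C(C)C)C(C)C)[C@H](OC(C)=O)[C@H](OC(=O)[C@@H](C)CC)[C@@H]12 | intermediate
47 | 9-O-acetyl-8-O-[(S)-2-methylbutanoyl]-(6R,7S,8R,9S)-8,9,14,15-tetrahydroxygermacra-1(10)Z,4E,11(13)-trien-12,6-olide (CNP0207247.12) | C=C1C(=O)O[C@@H]2/C=C(/CO)CC/C=C(/CO)[C@H](OC(C)=O)[C@H](OC(=O)[C@@H](C)CC)[C@@H]12 | target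

## Step count and risks

Total step count: 26. Longest linear sequence: 20 steps (steps 1–5, then 12–26).

**Step 18 (key step).**
- What may go wrong: loss of the C8 alkoxy group from the potassium enolate by β-elimination at the temperature the rearrangement needs; reaction through the other chair (ring bond C5 axial), which gives the ring-trans C1=C10 olefin; or through a boat, which inverts the C8/C9 relationship.
- Why: the enolate is a β-alkoxy enolate with a free cation, and the two chairs of a cis-dialkenyl substrate differ only in which ring bond is axial.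
- Fallback (neutral silyloxy-Cope, no enolate formed): 30 is silylated (Me3SiOTf, 2,6-lutidine) to the trimethylsilyl ether F1. F1 is heated in o-xylene (140–180 °C, base-washed glass) to rearrange to the ten-membered trimethylsilyl dienol ether F2. Mild methanolysis (K2CO3, MeOH, 0 °C) of F2 returns to the route at 33.

**Step 16.**
- What may go wrong: poor facial selectivity, i.e. addition anti to the C1 side chain through the rotamer in which that chain is pseudo-axial; and enolisation at C1 with loss of enantiopurity.
- Why: 6-alkenylcyclohexenones normally take nucleophiles trans to the substituent, and the alkoxide tether that should override this forms a seven-membered chelate of unproven strength.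
- Fallback (face blocking by a bulky Lewis acid instead of internal delivery): 26 is silylated (i-Pr3SiCl, imidazole) to the bis-triisopropylsilyl enone F3. F3 is complexed at −78 °C with MeAl(OAr)2 (Ar = 2,6-di-tert-butyl-4-methylphenyl), which occupies the open side of the carbonyl group. Vinyllithium reagent 27 then has to enter axially, cis to the C1 substituent, giving 30 directly.

**Step 13.**
- What may go wrong: formation of both enol ether geometries (the C9 configuration after step 18 depends on this geometry); β-elimination of the C6 silyloxy group or epimerisation at C1 by the basic ylide.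
- Why: Wittig alkoxymethylenations of ketones are often only moderately selective, and the ketone is a β-silyloxy ketone with an acidic α-hydrogen.
- Fallback (Horner–Wittig, with separation before a stereospecific elimination): chloromethyl ether 16 undergoes a Michaelis–Arbuzov reaction with ethyl diphenylphosphinite to give [(4-methoxybenzyloxy)methyl]diphenylphosphine oxide F4. Lithiated F4 (LiN(i-Pr)2, THF, −78 °C) adds to 21. The diastereomeric adducts are separated, and the β-hydroxy phosphine oxide F5 with the required relative configuration is treated with KH. Syn-elimination gives the single Z enol ether 23, which is methanolysed to 24 as in step 13.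

**Step 19.**
- What may go wrong: entry of the electrophile on the wrong face of C7; β-elimination of the C8 ether as the enolate warms; proton transfer to the extended dienolate.
- Why: the facial preference rests on the conformation of a ten-membered enolate, and bromoacetate alkylations of lithium enolates are slow at −78 °C.
- Fallback (set C7 by protonation instead of alkylation, which reverses the facial outcome): enolate 35 is condensed with methyl glyoxylate to the aldol adduct F6. F6 is dehydrated (MsCl, Et3N) to the alkylidene keto ester F7. Conjugate reduction of F7 with [(Ph3P)CuH]6 in wet benzene gives a copper enolate that is protonated at C7 from the ring periphery, returning to the route at 36.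

## Further compounds

F1 | step 18 | trimethylsilyl ether of 30 | C[Si](C)(C)O[C@]1(/C=C\OCOC)C=C(CO[Si](C(C)C)(C(C)C)C(C)C)CC[C@H]1/C(CO[Si](C(C)C)(C(C)C)C(C)C)=C/OCc1ccc(OC)cc1
F2 | step 18 | C6=C7 trimethylsilyl dienol ether of 33 (O6 cis to C8) | C[Si](C)(C)O/C1=C\[C@@H](OCOC)[C@@H](OCc2ccc(OC)cc2)/C(CO[Si](C(C)C)(C(C)C)C(C)C)=C\CC/C(CO[Si](C(C)C)(C(C)C)C(C)C)=C\1
F3 | step 16 | (6S)-6-[(Z)-1-(4-methoxybenzyloxy)-3-(triisopropylsilyloxy)prop-1-en-2-yl]-3-[(triisopropylsilyloxy)methyl]cyclohex-2-en-1-one | O=C1C=C(CO[Si](C(C)C)(C(C)C)C(C)C)CC[C@H]1/C(CO[Si](C(C)C)(C(C)C)C(C)C)=C/OCc1ccc(OC)cc1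
F4 | step 13 | [(4-methoxybenzyloxy)methyl]diphenylphosphine oxide | COc1ccc(COCP(=O)(c2ccccc2)c2ccccc2)cc1
F5 | step 13 | β-hydroxy phosphine oxide from 21 (one of the two adducts that eliminate to the Z enol ether) | C[Si](C)(C)O[C@H]1C=C(CO[Si](C(C)C)(C(C)C)C(C)C)CC[C@H]1[C@@](O)(CO[Si](CC)(CC)CC)[C@H](OCc1ccc(OC)cc1)P(=O)(c1ccccc1)c1ccccc1
F6 | step 19 | C7 aldol adduct of 33 with methyl glyoxylate (mixture at the two new centres) | O=C1/C=C(/CO[Si](C(C)C)(C(C)C)C(C)C)CC/C=C(/CO[Si](C(C)C)(C(C)C)C(C)C)[C@H](OCc2ccc(OC)cc2)[C@H](OCOC)C1C(O)C(=O)OC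
F7 | step 19 | C7 (methoxycarbonyl)methylidene derivative of 33 (E shown; either geometry serves) | O=C1/C=C(/CO[Si](C(C)C)(C(C)C)C(C)C)CC/C=C(/CO[Si](C(C)C)(C(C)C)C(C)C)[C@H](OCc2ccc(OC)cc2)[C@H](OCOC)/C1=C\C(=O)OC
A1 | alternative 1 | 14,15-bis-O-(tert-butyldimethylsilyl) ether of 47 | C=C1C(=O)O[C@@H]2/C=C(/CO[Si](C)(C)C(C)(C)C)CC/C=C(/CO[Si](C)(C)C(C)(C)C)[C@H](OC(C)=O)[C@H](OC(=O)[C@@H](C)CC)[C@@H]12
A2 | alternative 2 | ten-membered C2 phenyl sulfone with C6 O-(4-methoxybenzyl), C7 3-(4-methoxybenzyloxy)prop-1-en-2-yl, C8 O-tert-butyldimethylsilyl, C9 O-triethylsilyl and 14,15-bis-O-triisopropylsilyl groups (either C2 epimer) | COc1ccc(CO[C@@H]2/C=C(/CO[Si](C(C)C)(C(C)C)C(C)C)CC(S(=O)(=O)c3ccccc3)/C=C(/CO[Si](C(C)C)(C(C)C)C(C)C)[C@H](O[Si](CC)(CC)CC)[C@H](O[Si](C)(C)C(C)(C)C)[C@H]2C(=C)COCc2ccc(OC)cc2)cc1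
A3 | alternative 3 | 14,15-bis-O-(tert-butyldimethylsilyl) ether of 9-O-desacetyl-47 | C=C1C(=O)O[C@@H]2/C=C(/CO[Si](C)(C)C(C)(C)C)CC/C=C(/CO[Si](C)(C)C(C)(C)C)[C@H](O)[C@H](OC(=O)[C@@H](C)CC)[C@@H]12
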